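The route rests on forming the ring-fusion bond C1–C5 of the cyclopentane (ring A, C1–C5) by a 1,2-shift. Ring A is carried as a cyclobutanol (C1–C4) whose carbinol carbon C4 bears a trans-epoxide (C5–C6). A Lewis acid triggers a semipinacol ring expansion: quaternary C1 migrates from C4 to C5. One operation gives the five-membered ring, joins the quaternary to the tertiary carbon, sets C5 by inversion and unveils the C4 carbonyl and the C6 hydroxyl. It exploits the 1,3-dioxygenated triad C4(OH)–C5(H)–C6(O-acyl) that lies next to C1. C1 stems from an asymmetric allylic alkylation, C6 from (S)-epichlorohydrin. Isopropyl addition, metathesis (ring B), acylation and allylic oxidation follow.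

Key step: step 8

Numbering used (daucane numbers):
- Ring A is C1 (quaternary, CH3), C2, C3, C4 (OH, isopropyl) and C5 (H).
- Ring B is C1, C5, C6 (O-acyl), C7, C8 (CH3), C9 and C10 (C=O).

Assumption: the sense of induction of the PHOX ligand in step 4 is taken from the cyclohexanone series, where the (S)-ligand gives the (S)-2-allyl-2-methyl ketone. The (R)-ligand is therefore used for (R)-7.

Step 1
Reactants: 1 cyclopentane-1,3-dione
Product: 2 2-diazocyclopentane-1,3-dione
Conditions: 4-acetamidobenzenesulfonyl azide, Et3N, MeCN, 0 °C to rt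
Reagents that add atoms: 4-acetamidobenzenesulfonyl azide, CC(=O)Nc1ccc(cc1)S(=O)(=O)N=[N+]=[N-]
Why: Regitz diazo transfer, in which the doubly activated CH2 of the 1,3-diketone is deprotonated by the amine and takes over N2 from the sulfonyl azide; no stereocentre is formed.

Step 2
Reactants: 2 2-diazocyclopentane-1,3-dione, 3 allyl alcohol (prop-2-en-1-ol)
Product: 5 allyl 2-oxocyclobutane-1-carboxylate, via acylketene 4 (not isolated)
Conditions: toluene, 180 °C (sealed vessel, microwave)
Reagents that add atoms: none
Why: Wolff rearrangement of a cyclic 2-diazo-1,3-diketone, in which loss of N2 with a 1,2-shift contracts the ring to acylketene 4 and allyl alcohol traps it as the β-keto ester (labile stereocentre, racemic).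

Step 3
Reactants: 5 allyl 2-oxocyclobutane-1-carboxylate
Product: 6 allyl 1-methyl-2-oxocyclobutane-1-carboxylate (racemic)
Conditions: MeI, K2CO3, acetone, rt to 50 °C
Reagents that add atoms: iodomethane, CI
Why: C-alkylation of the soft β-keto ester enolate with a small electrophile; the quaternary centre may form racemic because it is erased and reset in step 4.

Step 4
Reactants: 6 allyl 1-methyl-2-oxocyclobutane-1-carboxylate
Product: 7 (R)-2-allyl-2-methylcyclobutan-1-one
Conditions: Pd2(dba)3 (2.5 mol %), (R)-4-tert-butyl-2-[2-[bis(4-trifluoromethylphenyl)phosphanyl]-5-(trifluoromethyl)phenyl]-4,5-dihydrooxazole (6 mol %), toluene, 20 °C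
Reagents that add atoms: none
Why: Decarboxylative asymmetric allylic alkylation (Tsuji–Trost type), in which ionisation by zerovalent palladium and loss of CO2 turn both enantiomers of 6 into one prochiral enolate/π-allyl pair and the (R)-PHOX ligand controls the face of C–C bond formation, setting C1 as (R).

Step 5
Reactants: 8 (S)-epichlorohydrin
Product: 9 (S)-1-chloro-4-methylpent-4-en-2-ol
Conditions: isopropenylmagnesium bromide, CuI (10 mol %), THF, −40 °C; then H2O
Reagents that add atoms: isopropenylmagnesium bromide, C=C(C)[Mg]Br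
Why: Copper-catalysed Grignard opening of the epoxide at its unsubstituted carbon is faster than displacement of chloride, and the C–O bond at the stereocentre (future C6) is not touched.

Step 6
Reactants: 9 (S)-1-chloro-4-methylpent-4-en-2-ol
Product: 10 (S)-2-(2-methylallyl)oxirane
Conditions: powdered NaOH, Et2O, rt
Reagents that add atoms: none
Why: Intramolecular Williamson reaction (3-exo-tet) of the chlorohydrin; the stereocentre keeps its C–O bond, so the (S) configuration is retained.

Step 7
Reactants: 10 (S)-2-(2-methylallyl)oxirane, 7 (R)-2-allyl-2-methylcyclobutan-1-one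
Product: 12 (2R)-2-allyl-2-methyl-1-[(2R,3S)-3-(2-methylallyl)oxiran-2-yl]cyclobutan-1-ol (both carbinol epimers), via oxiranyllithium 11 (not isolated)
Conditions: s-BuLi, 3,7-dibutyl-3,7-diazabicyclo[3.3.1]nonane, hexane, −90 °C; then 7, −90 to −40 °C; then H2O
Reagents that add atoms: none
Why: Diamine-assisted α-lithiation of a terminal epoxide removes the ring hydrogen trans to the substituent, and the oxiranyllithium, configurationally stable at −90 °C, adds with retention to the strained, highly electrophilic cyclobutanone (1,2-addition), so C5 follows from C6 while the carbinol centre forms as a mixture that step 8 erases.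

Step 8
Reactants: 12 (2R)-2-allyl-2-methyl-1-[(2R,3S)-3-(2-methylallyl)oxiran-2-yl]cyclobutan-1-ol
Product: 13 (2S,3R)-3-allyl-2-[(1S)-1-hydroxy-3-methylbut-3-en-1-yl]-3-methylcyclopentan-1-one
Conditions: BF3·OEt2 (0.3 equiv), CH2Cl2, −78 to −40 °C; aq NaHCO3
Reagents that add atoms: none
Why: BF3 binds the epoxide oxygen and, as the C5–O bond lengthens, the strained cyclobutane bond C4–C1 lying antiperiplanar to it shifts to C5 while the carbinol oxygen closes to the C4 carbonyl, a concerted push–pull semipinacol rearrangement of a tertiary 2,3-epoxy alcohol, which is the classical cyclobutanol-to-cyclopentanone ring expansion. No ring is closed by cyclisation: ring A arises by a 1,2-alkyl shift that enlarges the four-membered ring C1–C2–C3–C4 by the formerly exocyclic carbon C5. C5 is set by inversion at the epoxide carbon, C6 keeps the C–O bond it brought from 10, C1 migrates with retention, and the carbinol carbon becomes trigonal, so both epimers of 12 converge on one product. The step needs migration of C1 rather than C3 and opening at C5 rather than C6; the quaternary C1 carries developing positive charge better than the CH2 group, and only cleavage at C5 is assisted by the neighbouring carbinol and by release of ring strain. Low temperature and a substoichiometric Lewis acid should keep the 1,1-disubstituted alkene from attacking the activated epoxide and avoid dehydration or epimerisation of the aldol-type product.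

Step 9
Reactants: 13 (2S,3R)-3-allyl-2-[(1S)-1-hydroxy-3-methylbut-3-en-1-yl]-3-methylcyclopentan-1-one
Product: 14 (1R,2S,3R)-3-allyl-2-[(1S)-1-hydroxy-3-methylbut-3-en-1-yl]-3-methyl-1-(propan-2-yl)cyclopentan-1-ol
Conditions: anhydrous CeCl3, i-PrMgCl (excess), THF, −78 to −20 °C; then H2O
Reagents that add atoms: isopropylmagnesium chloride, CC(C)[Mg]Cl
Why: Organocerium 1,2-addition, in which the weakly basic isopropylcerium reagent adds to the enolisable aldol-type ketone without β-hydride reduction, enolisation or retro-aldol cleavage and attacks C4 from the ring face opposite to the C5 side chain (the face of H5), placing isopropyl trans and the new hydroxyl cis to that chain, i.e. (R) at C4.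

Step 10
Reactants: 14 (1R,2S,3R)-3-allyl-2-[(1S)-1-hydroxy-3-methylbut-3-en-1-yl]-3-methyl-1-(propan-2-yl)cyclopentan-1-ol
Product: 15 (3R,3aS,4S,8aR)-6,8a-dimethyl-3-(propan-2-yl)-1,2,3,3a,4,5,8,8a-octahydroazulene-3,4-diol
Conditions: second-generation Hoveyda–Grubbs catalyst (5 mol %), 1,4-benzoquinone (10 mol %), toluene (high dilution), 80 °C
Reagents that add atoms: none
Why: Ring-closing metathesis of the allyl and methallyl termini closes ring B as a seven-membered ring with the trisubstituted C8=C9 alkene, driven by loss of ethene; the trans arrangement of the two arms on ring A gives the trans ring fusion and no stereocentre is touched.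

Step 11
Reactants: 15 (3R,3aS,4S,8aR)-6,8a-dimethyl-3-(propan-2-yl)-1,2,3,3a,4,5,8,8a-octahydroazulene-3,4-diol, 16 3,4,5-trimethoxybenzoyl chloride
Product: 17 (3R,3aS,4S,8aR)-3-hydroxy-6,8a-dimethyl-3-(propan-2-yl)-1,2,3,3a,4,5,8,8a-octahydroazulen-4-yl 3,4,5-trimethoxybenzoate
Conditions: Et3N, DMAP (cat.), CH2Cl2, 0 °C to rt
Reagents that add atoms: none
Why: DMAP-catalysed acylation distinguishes the secondary C6–OH from the hindered tertiary C4–OH, which does not react under these conditions, and C6 keeps its configuration because its C–O bond is not broken.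

Step 12
Reactants: 17 (3R,3aS,4S,8aR)-3-hydroxy-6,8a-dimethyl-3-(propan-2-yl)-1,2,3,3a,4,5,8,8a-octahydroazulen-4-yl 3,4,5-trimethoxybenzoate
Product: 18 (3R,3aS,4S,8aS)-3-hydroxy-6,8a-dimethyl-8-oxo-3-(propan-2-yl)-1,2,3,3a,4,5,8,8a-octahydroazulen-4-yl 3,4,5-trimethoxybenzoate (target)
Conditions: Rh2(cap)4 (dirhodium tetrakis(caprolactamate), 1 mol %), 70 % aq t-BuOOH (excess), 1,2-dichloroethane, 40 °C
Reagents that add atoms: tert-butyl hydroperoxide, CC(C)(C)OO
Why: Radical allylic C–H oxidation by the dirhodium caprolactamate/tert-butylperoxyl system turns a ring CH2 next to a trisubstituted alkene into the β-methyl enone (as 1-methylcycloalkenes give 3-methylcycloalkenones); C10 should be preferred because C7–H is deactivated and shielded by the adjacent acyloxy group, and no stereocentre is affected.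

Compound list
1 | cyclopentane-1,3-dione | O=C1CCC(=O)C1 | starting material
2 | 2-diazocyclopentane-1,3-dione | O=C1CCC(=O)C1=[N+]=[N-] | intermediate
3 | allyl alcohol (prop-2-en-1-ol) | C=CCO | starting material
4 | 2-(oxomethylidene)cyclobutan-1-one (acylketene, not isolated) | O=C=C1CCC1=O | intermediate
5 | allyl 2-oxocyclobutane-1-carboxylate (racemic, labile centre) | C=CCOC(=O)C1CCC1=O | intermediate
6 | allyl 1-methyl-2-oxocyclobutane-1-carboxylate (racemic) | C=CCOC(=O)C1(C)CCC1=O | intermediate
7 | (R)-2-allyl-2-methylcyclobutan-1-one | C=CC[C@@]1(C)CCC1=O | intermediate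
8 | (S)-epichlorohydrin | ClC[C@@H]1CO1 | starting material
9 | (S)-1-chloro-4-methylpent-4-en-2-ol | C=C(C)C[C@H](O)CCl | intermediate
10 | (S)-2-(2-methylallyl)oxirane | C=C(C)C[C@H]1CO1 | intermediate
11 | trans-(3S)-3-(2-methylallyl)oxiran-2-yllithium (lithium trans to the side chain, not isolated) | [Li][C@@H]1O[C@H]1CC(C)=C | intermediate
12 | (2R)-2-allyl-2-methyl-1-[(2R,3S)-3-(2-methylallyl)oxiran-2-yl]cyclobutan-1-ol (carbinol centre as a mixture, erased in step 8) | C=CC[C@@]1(C)CCC1(O)[C@@H]2O[C@H]2CC(C)=C | intermediate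
13 | (2S,3R)-3-allyl-2-[(1S)-1-hydroxy-3-methylbut-3-en-1-yl]-3-methylcyclopentan-1-one | C=CC[C@@]1(C)CCC(=O)[C@@H]1[C@@H](O)CC(C)=C | intermediate
14 | (1R,2S,3R)-3-allyl-2-[(1S)-1-hydroxy-3-methylbut-3-en-1-yl]-3-methyl-1-(propan-2-yl)cyclopentan-1-ol | C=CC[C@@]1(C)CC[C@@](O)(C(C)C)[C@@H]1[C@@H](O)CC(C)=C | intermediate
15 | (3R,3aS,4S,8aR)-6,8a-dimethyl-3-(propan-2-yl)-1,2,3,3a,4,5,8,8a-octahydroazulene-3,4-diol (trans-fused dauc-8-ene-4,6-diol) | O[C@H]1CC(C)=CC[C@@]2(C)CC[C@@](O)(C(C)C)[C@H]12 | intermediate
16 | 3,4,5-trimethoxybenzoyl chloride | COc1cc(C(=O)Cl)cc(OC)c1OC | starting material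
17 | 6-O-(3,4,5-trimethoxybenzoyl) derivative of 15 | COc1cc(C(=O)O[C@H]2CC(C)=CC[C@@]3(C)CC[C@@](O)(C(C)C)[C@H]23)cc(OC)c1OC | intermediate
18 | CNP0218356.1, 10-oxo derivative of 17 | COc1cc(C(=O)O[C@H]2CC(C)=CC(=O)[C@@]3(C)CC[C@@](O)(C(C)C)[C@H]23)cc(OC)c1OC | target

Total step count: 12. Longest linear sequence: 10 (steps 1–4 and 7–12).

Steps most likely to fail

Step 7.
- What may go wrong: the oxiranyllithium may decompose by carbenoid pathways. The base may instead remove the allylic C7 hydrogen and open the epoxide by β-elimination. The ketone may be enolised instead of attacked.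
- Fallback (sets out from 7, returns at 12): the C5–C6 unit is brought in as an alkene and oxidised afterwards.
- Hydrozirconation of 2-methylpent-1-en-4-yne with Cp2ZrHCl gives (E)-4-methylpenta-1,4-dienylzirconocene chloride F1.
- Iodinolysis then gives (E)-1-iodo-4-methylpenta-1,4-diene F2.
- Iodine–lithium exchange (t-BuLi, Et2O, −78 °C) gives (E)-4-methylpenta-1,4-dienyllithium F3.
- F3 adds to 7 to give the tertiary allylic alcohol (2R)-2-allyl-2-methyl-1-[(E)-4-methylpenta-1,4-dienyl]cyclobutan-1-ol F4.
- A hydroxyl-directed, ligand-controlled epoxidation (Hf(OtBu)4, chiral bis-hydroxamic acid ligand, cumene hydroperoxide, toluene) should touch only the allylic alkene and lead to 12.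

Step 12.
- What may go wrong: hydrogen abstraction may occur at C7 or at the C8 methyl group. The allyl radical may be trapped at tertiary C8. Over-oxidation may erode the material.
- Fallback (sets out from 17, returns at 18): the oxygen is brought to C10 by an ionic 1,3-transposition.
- mCPBA epoxidises the only alkene to the 8,9-epoxide of 17 F5.
- Sodium phenylselenide (PhSeSePh, NaBH4, EtOH) opens it at the secondary C9 to the 8-hydroxy-9-phenylselanyl compound F6.
- H2O2 gives the selenoxide F7, which can eliminate only towards C10–H. This gives the tertiary allylic alcohol 8-hydroxy-dauc-9-ene ester F8.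
- Pyridinium chlorochromate (C5H5NH[CrO3Cl]) in CH2Cl2 then effects the oxidative allylic transposition (Babler–Dauben oxidation) to 18.

Step 9.
- What may go wrong: β-hydride reduction, enolisation with epimerisation at C5, retro-aldol cleavage, or poor facial selectivity on the flexible monocyclic ketone.
- Fallback (sets out from 13, returns at 15): ring B is closed first and a smaller nucleophile without β-hydrogen is used.
- Ring-closing metathesis of 13 gives the trans-fused (3aS,4S,8aR)-4-hydroxy-6,8a-dimethyl-2,3a,4,5,8,8a-hexahydroazulen-3(1H)-one F9.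
- Isopropenylmagnesium bromide/CeCl3 adds from the face opposite to the angular methyl group to give the 3-isopropenyl-3,4-diol F10.
- Chemoselective hydrogenation of the 1,1-disubstituted alkene with RhCl(PPh3)3 and H2 gives 15.

Further compounds
F1 | step 7 | (E)-4-methylpenta-1,4-dienylzirconocene chloride | C=C(C)C/C=C/[Zr](Cl)(C1C=CC=C1)C1C=CC=C1
F2 | step 7 | (E)-1-iodo-4-methylpenta-1,4-diene | I/C=C/CC(C)=C
F3 | step 7 | (E)-4-methylpenta-1,4-dienyllithium | [Li]/C=C/CC(C)=C
F4 | step 7 | (2R)-2-allyl-2-methyl-1-[(E)-4-methylpenta-1,4-dienyl]cyclobutan-1-ol (carbinol epimers) | C=CC[C@@]1(C)CCC1(O)/C=C/CC(C)=C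
F5 | step 12 | 8,9-epoxide of 17 (configuration at C8 and C9 inconsequential) | COc1cc(C(=O)O[C@H]2CC3(C)OC3C[C@@]4(C)CC[C@@](O)(C(C)C)[C@H]24)cc(OC)c1OC
F6 | step 12 | 8-hydroxy-9-phenylselanyl derivative of 17 | COc1cc(C(=O)O[C@H]2CC(C)(O)C([Se]c3ccccc3)C[C@@]4(C)CC[C@@](O)(C(C)C)[C@H]24)cc(OC)c1OC
F7 | step 12 | selenoxide of F6 | COc1cc(C(=O)O[C@H]2CC(C)(O)C([Se](=O)c3ccccc3)C[C@@]4(C)CC[C@@](O)(C(C)C)[C@H]24)cc(OC)c1OC
F8 | step 12 | 8-hydroxy-dauc-9-ene ester (tertiary allylic alcohol) | COc1cc(C(=O)O[C@H]2CC(C)(O)C=C[C@@]3(C)CC[C@@](O)(C(C)C)[C@H]23)cc(OC)c1OC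
F9 | step 9 | (3aS,4S,8aR)-4-hydroxy-6,8a-dimethyl-2,3a,4,5,8,8a-hexahydroazulen-3(1H)-one | O[C@H]1CC(C)=CC[C@@]2(C)CCC(=O)[C@H]12
F10 | step 9 | (3S,3aS,4S,8aR)-6,8a-dimethyl-3-(prop-1-en-2-yl)-1,2,3,3a,4,5,8,8a-octahydroazulene-3,4-diol | O[C@H]1CC(C)=CC[C@@]2(C)CC[C@@](O)(C(C)=C)[C@H]12
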